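## Analysis of the target

Numbering used throughout: C1 is the lactone carbonyl, C2 its methylene, C3 the methine on the peroxide, C4 the methyl-bearing lactone carbon, C5 a methylene, C6 the methyl-bearing peroxide carbon, and C7–C16 the chain, with the methine C8, E double bonds at C11=C12 and C15=C16, and phenyl on C16. The core is a 1,2-dioxane (ring A: C3, C4, C5, C6 and the two peroxide oxygens) cis-fused along C3–C4 to a γ-lactone (ring B: C1, C2, C3, C4 and the lactone oxygen). There are four stereocentres, C3 (S), C4 (S), C6 (R) and C8 (R). C3 and C4 are adjacent and tied by the cis ring fusion; C6 stands 1,3 to C4 with the two ring methyl groups cis and the side chain on the lactone face; C8 lies outside the rings, two bonds from C6, with no cyclic relation to the other three. C4 and C6 are fully substituted oxygen-bearing carbons, and the O–O bond joins a secondary carbon (C3) to a tertiary one (C6). The O–O bond does not tolerate low-valent metals or strong base (the C3–H is prone to base-induced fragmentation), and the styrene and the C11=C12 alkene rule out ozone, peracids and hydrogenation. The synthesis is hard because the tertiary peroxide carbon cannot be made by substitution, C8 cannot be controlled from the ring, and the peroxide must come in late under conditions that spare two alkenes. The strategy rests on C7 and C8: C8 is an isolated methyl-bearing methine and C7 is the single methylene linking it to C6, so a terminal C7=C8 alkene can take methyl at C8 and a metal at C7, and that metal can be coupled to an sp2 C6 whose exocyclic methylene later serves as the site of peroxide ring closure and as the future C6 methyl.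

## Retrosynthetic reasoning

**Ring B (C1–O bond).** The lactone bond is cut first, together with the silyl group on the C4 oxygen: target 28 goes back to hydroxy ester 27 and its silyl ether 26. The lactone is the most base-sensitive part and the tertiary C4 oxygen is otherwise inert, so closing ring B last under acid costs nothing. The forward step has to free the C4 hydroxyl and acylate it intramolecularly without harming the O–O bond.

**C2–C3 bond.** Ester 26 is cut into the cyclic peroxy acetal 24 and the two-carbon nucleophile 25. C3 is the only ring A carbon that carries a peroxide oxygen and a hydrogen, so it is at the aldehyde oxidation level and can act as an electrophile (peroxycarbenium ion) once ring A exists. Cutting here keeps the ester out of all earlier organometallic steps. The forward reaction must ionise the C3–OMe bond and not the O–O bond, and must bring the nucleophile in cis to the C4 oxygen.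

**C6–O bond (ring A).** Compound 24 comes from organomercurial 23, and this from the open-chain hydroperoxy acetal 22, in which C6 is the substituted end of a 1,1-disubstituted alkene. This cut is preferred to the C3–O bond because a tertiary peroxide carbon cannot be made by displacement, whereas Markovnikov attack of a hydroperoxide on an activated alkene builds it directly and the metal-bearing methylene becomes the C6 methyl. The forward reaction has to close a six-membered ring in the exo mode at the 1,1-disubstituted alkene in the presence of two 1,2-disubstituted ones.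

**C3–OOH bond.** The hydroperoxy group on C3 is traced to a methoxy group: 22 from dimethyl acetal 21. An acetal is the form of the C3 aldehyde that survives organoaluminium and organozinc reagents, and exchange of one alkoxy group for a hydroperoxy group needs only a Lewis acid and a peroxide source. The forward step must stop at mono-exchange.

**C6–C7 and C8–CH3 bonds (central cut).** Compound 21 is divided at C6–C7 and loses the methyl group on C8, giving bromoalkene 17 (C3–C6), triene 9 (C7–C16) and the methyl donor 18; alane 19 and zinc species 20 lie in between. C6–C7 separates the half carrying C4 from the half carrying the chain, and C8 next to it is a methyl-bearing methine, so one carbometalation creates C8 and supplies the C7 nucleophile. No other cut gives two skeletal bonds, a stereocentre and the fragment union together. The forward reaction must add methyl to the terminal alkene only, with face control from the catalyst, and pass the primary alkyl group to palladium faster than methyl.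

**Triene 9.** It is cut at C11=C12 into aldehyde 4 and sulfone 8, because an E alkene in the middle of an unfunctionalised chain is best made by a sulfone olefination with inherent E preference. Aldehyde 4 goes back through ester 3 to allylic alcohol 1 and orthoester 2, a sigmatropic rearrangement that fixes the E geometry of C15=C16. Sulfone 8 comes from sulfide 7, assembled from bromide 5 and thiol 6.

**Bromoalkene 17.** Functional-group changes lead back to aldehyde 16, ester 15 and hydroxy ester 14, and the C4–C5 bond is then cut: 14 arises from the alkylated dioxolanone 13, made from dioxolanone 11 and dibromide 12, and 11 from hydroxy acid 10. C4 is the stereocentre of 10, whose hydrogen is replaced by C5 with retention through the temporary acetal centre, so its absolute configuration comes from the chiral pool. The vinylic bromine of 12 is carried along as the coupling handle.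

## Alternatives that were turned down

**Alternative 1:** The C4–O bond of ring B is cut back to a C4–H bond, so the precursor is 2-{(3S,4R,6R)-6-[(2R)-5-(acetyloxy)-2-methylpentyl]-4,6-dimethyl-1,2-dioxan-3-yl}acetic acid A1, with C4 as a methyl-bearing methine and the chain cut short at C11. In the forward step Mn(OTf)2(pdp) and H2O2 give a high-valent manganese oxo species bound to the carboxylate; it abstracts the tertiary γ-hydrogen at C4 and the bound carboxylate rebounds, closing ring B to give (4R)-5-[(3R,4aS,7aS)-3,4a-dimethyl-6-oxohexahydro-3H-furo[3,2-c][1,2]dioxin-3-yl]-4-methylpentyl acetate A2.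
- For: no protecting group on C4, and the tether forces the cis ring fusion. On the C3/C4 relationship this is stronger than the chosen route, which sets C3 by an intermolecular addition.
- Against: a strong oxidant must act on a substrate that already contains the O–O bond. The C3–H bond, α to a peroxide oxygen, is weaker than the C4–H bond, and abstraction there destroys ring A. The tertiary C8–H is a second competitor. Alkenes cannot be present, so both E alkenes and the phenyl group would have to be added after the peroxy-lactone is complete. A1 still needs C3, C4, C6 and C8 to be set beforehand, which is no easier than the original problem.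
- Comparison: the chosen strategy takes the C4 oxygen and its absolute configuration from the chiral pool, keeps oxidants away from the peroxide and carries the complete side chain through the fragment union. It gives up the guaranteed ring fusion.

**Alternative 2:** Ring A is cut at a C4=C5 double bond, leading back to the acyclic peroxide tert-butyl (3S)-3-{[(3R,5R)-8-{[tert-butyl(dimethyl)silyl]oxy}-3,5-dimethyloct-1-en-3-yl]peroxy}-4-methylpent-4-enoate A3 (isopropenyl on C3, vinyl on C6). The second-generation Grubbs catalyst would join the two alkenes to give tert-butyl 2-{(3S,6R)-6-[(2R)-5-{[tert-butyl(dimethyl)silyl]oxy}-2-methylpentyl]-4,6-dimethyl-3,6-dihydro-1,2-dioxin-3-yl}acetate A4.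
- For: C3 and C6 are fixed in the open chain and cannot be scrambled by the ring closure. On C6 this is stronger than the chosen route, which expects little control there. Metathesis catalysts tolerate dialkyl peroxides.
- Against: after the ring closure the C4=C5 alkene of A4 must be hydrated with oxygen at C4 on the face cis to the C3 arm. Radical hydration puts a radical β to a peroxide oxygen, and polar methods end in reductions that endanger the O–O bond. A3 needs an enantioenriched tertiary allylic hydroperoxide and its alkylation at a secondary allylic carbon that has an ester in the β position, where allylic transposition and elimination compete. The ring closure must form a trisubstituted alkene next to a quaternary centre. The side-chain alkenes must be absent, so the tail is added afterwards.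
- Comparison: more steps, and the hardest stereocentre (C4) is left to a late step on a fragile ring. The chosen route has C4 secure from the start.

**Alternative 3:** Ring A is cut at C6–O. Hg(OAc)2 activates the 1,1-disubstituted alkene of a hydroperoxy acetal and the hydroperoxide oxygen attacks C6 in the 6-exo mode, giving acetoxy({(3S,4S,6R)-3-methoxy-4-methyl-6-[(2R,5E,9E)-2-methyl-10-phenyldeca-5,9-dien-1-yl]-4-[(triethylsilyl)oxy]-1,2-dioxan-6-yl}methyl)mercury A5.
- For: a mild, non-reducing and non-basic way to make the tertiary peroxide carbon with Markovnikov regiochemistry, with the mercurated methylene becoming the C6 methyl. On reliability of ring formation it is as strong as the chosen route, because the chosen route uses the same closure as step 14; A5 is the 3S epimer of compound 23.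
- Against, as a guiding idea: it deals with ring A only. It leaves open where C8 comes from and how C6–C7 is made, gives little control at C6, and needs the whole C3–C16 chain with C4 and C8 in place beforehand. If that chain were assembled linearly from an enantiopure C8 building block, the C8 purity would be higher than a catalytic carbometalation can promise, but the sequence would be longer.
- Comparison: the chosen strategy supplies the part this alternative lacks. It creates C8 catalytically while joining the two halves, and delivers exactly the alkene this ring closure requires.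

Key step: step 12

Assumption on the chemistry: the (−)-enantiomer of bis(1-neomenthylindenyl)zirconium dichloride is taken to be the one that gives (R)-2-methylalkyl metals from 1-alkenes; if the sense is reversed for triene 9, the (+)-enantiomer is used and nothing else changes.

## Route

Step 1
Reactants: 1 1-phenylprop-2-en-1-ol (racemic); 2 triethyl orthoacetate
Product: 3 ethyl (4E)-5-phenylpent-4-enoate
Conditions: 2 (5 equiv), EtCO2H (cat.), 140 °C, EtOH distilled off
Reagents that add atoms: none
Why: Johnson–Claisen rearrangement: the mixed ketene acetal from 1 and 2 undergoes a [3,3]-sigmatropic shift through a chair with the phenyl group equatorial, so the new C15=C16 bond is E and conjugated with the ring.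

Step 2
Reactants: 3 ethyl (4E)-5-phenylpent-4-enoate
Product: 4 (4E)-5-phenylpent-4-enal
Conditions: iBu2AlH (1.05 equiv), CH2Cl2, −78 °C; KNa tartrate (aq)
Reagents that add atoms: none
Why: Partial reduction of an ester with iBu2AlH at −78 °C; the aluminium hemiacetal survives until work-up and the alkene and arene are not touched.

Step 3
Reactants: 5 5-bromopent-1-ene; 6 1-phenyl-1H-tetrazole-5-thiol
Product: 7 5-(pent-4-en-1-ylsulfanyl)-1-phenyl-1H-tetrazole
Conditions: K2CO3, acetone, reflux
Reagents that add atoms: none
Why: S-Alkylation of the thiolate with a primary bromide (SN2); sulfur is far more nucleophilic than the ring nitrogens.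

Step 4
Reactants: 7 5-(pent-4-en-1-ylsulfanyl)-1-phenyl-1H-tetrazole
Product: 8 5-(pent-4-ene-1-sulfonyl)-1-phenyl-1H-tetrazole
Conditions: H2O2 (30% aq), (NH4)6Mo7O24·4H2O (cat.), EtOH, 0 °C → rt
Reagents that add atoms: hydrogen peroxide, OO
Why: Molybdate-catalysed oxidation of a sulfide to the sulfone; an unactivated terminal alkene is not epoxidised under these conditions.

Step 5
Reactants: 8 5-(pent-4-ene-1-sulfonyl)-1-phenyl-1H-tetrazole; 4 (4E)-5-phenylpent-4-enal
Product: 9 (5E,9E)-10-phenyldeca-1,5,9-triene
Conditions: KN(SiMe3)2, DME, −60 °C; then 4, −60 °C → rt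
Reagents that add atoms: none
Why: Julia–Kocienski olefination forming C11=C12: the sulfonyl carbanion adds to 4, then Smiles rearrangement and loss of SO2 and the tetrazololate follow; the potassium counter-ion in DME favours the anti adduct and so the E alkene. The other two alkenes are spectators.

Step 6
Reactants: 10 (R)-lactic acid
Product: 11 (2R,5R)-2-tert-butyl-5-methyl-1,3-dioxolan-4-one
Conditions: tBuCHO, TsOH·H2O (cat.), H2SO4 (cat.), pentane, reflux (water separator); crystallisation from pentane/Et2O, −78 °C
Reagents that add atoms: pivalaldehyde (2,2-dimethylpropanal), CC(C)(C)C=O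
Why: Acid-catalysed acetalisation of the α-hydroxy acid with azeotropic removal of water (dioxolanone for self-regeneration of stereocentres); the cis isomer predominates and is purified by low-temperature crystallisation, so the acetal carbon now stores the configuration of 10.

Step 7
Reactants: 11 (2R,5R)-2-tert-butyl-5-methyl-1,3-dioxolan-4-one; 12 2,3-dibromoprop-1-ene
Product: 13 (2R,5S)-5-(2-bromoprop-2-en-1-yl)-2-tert-butyl-5-methyl-1,3-dioxolan-4-one
Conditions: LiN(iPr)2, THF, −78 °C; then 12, −78 → −20 °C
Reagents that add atoms: none
Why: Enolate alkylation with self-regeneration of the stereocentre: the allylic bromide of 12 attacks the planar lithium enolate on the face anti to the tert-butyl group, replacing the former hydrogen with retention and setting the quaternary centre that becomes C4 (S). The vinylic bromide does not react.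

Step 8
Reactants: 13 (2R,5S)-5-(2-bromoprop-2-en-1-yl)-2-tert-butyl-5-methyl-1,3-dioxolan-4-one
Product: 14 methyl (2S)-4-bromo-2-hydroxy-2-methylpent-4-enoate
Conditions: NaOMe (0.3 equiv), MeOH, 0 °C → rt
Reagents that add atoms: methanol, CO
Why: Methoxide-catalysed transesterification opens the dioxolanone; the hemiacetal alkoxide collapses with release of the aldehyde auxiliary, leaving the tertiary α-hydroxy ester with the stereocentre untouched.

Step 9
Reactants: 14 methyl (2S)-4-bromo-2-hydroxy-2-methylpent-4-enoate
Product: 15 methyl (2S)-4-bromo-2-methyl-2-[(triethylsilyl)oxy]pent-4-enoate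
Conditions: Et3SiOTf, 2,6-lutidine, CH2Cl2, 0 °C
Reagents that add atoms: triethylsilyl trifluoromethanesulfonate, CC[Si](CC)(CC)OS(=O)(=O)C(F)(F)F
Why: Silylation of a hindered tertiary alcohol with a silyl triflate and a non-nucleophilic base; the triethylsilyl group masks the C4 oxygen against the organometallic reagents of step 12 and is removable with acid at the end.

Step 10
Reactants: 15 methyl (2S)-4-bromo-2-methyl-2-[(triethylsilyl)oxy]pent-4-enoate
Product: 16 (2S)-4-bromo-2-methyl-2-[(triethylsilyl)oxy]pent-4-enal
Conditions: iBu2AlH (1.1 equiv), CH2Cl2, −78 °C; KNa tartrate (aq)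
Reagents that add atoms: none
Why: Partial ester reduction with iBu2AlH; α-silyloxy esters give stable tetrahedral aluminium adducts at −78 °C, and the quaternary α-carbon cannot epimerise.

Step 11
Reactants: 16 (2S)-4-bromo-2-methyl-2-[(triethylsilyl)oxy]pent-4-enal
Product: 17 {[(2S)-4-bromo-1,1-dimethoxy-2-methylpent-4-en-2-yl]oxy}triethylsilane
Conditions: MeOSiMe3 (3 equiv), Me3SiOTf (5 mol %), CH2Cl2, −78 → −30 °C; pyridine quench
Reagents that add atoms: methoxytrimethylsilane, CO[Si](C)(C)C
Why: Noyori acetalisation: Me3SiOTf-catalysed reaction of the aldehyde with the methyl silyl ether forms the dimethyl acetal under aprotic conditions at low temperature, which spares the tertiary silyl ether and the bromoalkene.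

Step 12
Reactants: 9 (5E,9E)-10-phenyldeca-1,5,9-triene; 18 trimethylaluminium; 17 {[(2S)-4-bromo-1,1-dimethoxy-2-methylpent-4-en-2-yl]oxy}triethylsilane
Product: 21 triethyl{[(2S,6R,9E,13E)-1,1-dimethoxy-2,6-dimethyl-4-methylidene-14-phenyltetradeca-9,13-dien-2-yl]oxy}silane, via alkylalane 19 (not isolated), via alkylzinc triflate 20 (not isolated)
Conditions: 9 (1.6 equiv), 18 (3 equiv), (−)-bis(1-neomenthylindenyl)zirconium dichloride (5 mol %), methylaluminoxane (MeAlO)n (cat.), CH2Cl2, 0 °C → rt; volatiles and excess 18 removed in vacuo; Zn(OTf)2, DMF, 70 °C; then 17 (1.0 equiv), Pd(PPh3)4 (5 mol %), DMF, rt → 50 °C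
Reagents that add atoms: none
Why: Zirconium-catalysed asymmetric carboalumination followed by Negishi coupling; the closest known reaction is the one-flask methylalumination of a 1-alkene and palladium-catalysed alkenylation of the resulting alane. A cationic methylzirconocene formed from 18 and the chiral dichloride inserts the terminal C7=C8 bond of 9 with zirconium on C7 and methyl on C8, and exchange with aluminium releases alane 19 and the catalyst. The alkene face is chosen by the neomenthylindenyl ligands alone, which sets C8 as R; selectivity for unfunctionalised 1-alkenes in this reaction class is moderate, so some C8 epimer is expected and is carried along as a diastereomer. Only monosubstituted alkenes insert, so the 1,2-disubstituted C11=C12 and C15=C16 bonds are left alone, and the chlorinated solvent disfavours hydride transfer and cyclisation onto C11=C12. After excess 18 is pumped off, Zn(OTf)2 in DMF moves the primary alkyl group to zinc (20); zerovalent palladium inserts into the C6–Br bond of 17, and transmetalation and reductive elimination form C6–C7. No ring is closed in this step. Alkyl transfer must win over methyl transfer, which is why the alane is used in excess over 17; the acetal, the silyl ether and the C4 centre of 17 are inert to alkylzinc reagents in DMF.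

Step 13
Reactants: 21 triethyl{[(2S,6R,9E,13E)-1,1-dimethoxy-2,6-dimethyl-4-methylidene-14-phenyltetradeca-9,13-dien-2-yl]oxy}silane
Product: 22 {[(2S,6R,9E,13E)-1-hydroperoxy-1-methoxy-2,6-dimethyl-4-methylidene-14-phenyltetradeca-9,13-dien-2-yl]oxy}triethylsilane (both C1 epimers)
Conditions: H2O2·urea (10 equiv), Sc(OTf)3 (10 mol %), MeOH, rt
Reagents that add atoms: hydrogen peroxide (as its urea adduct), OO
Why: Lewis acid-catalysed acetal exchange: Sc(OTf)3 ionises one C3–OMe bond and H2O2 captures the oxocarbenium ion, while methanol as solvent holds the product at the mono-hydroperoxy acetal. C3 becomes a stereocentre without control, which does not matter because it is planarised again in step 16.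

Step 14
Reactants: 22 {[(2S,6R,9E,13E)-1-hydroperoxy-1-methoxy-2,6-dimethyl-4-methylidene-14-phenyltetradeca-9,13-dien-2-yl]oxy}triethylsilane (both C1 epimers)
Product: 23 acetoxy({(4S,6R)-3-methoxy-4-methyl-6-[(2R,5E,9E)-2-methyl-10-phenyldeca-5,9-dien-1-yl]-4-[(triethylsilyl)oxy]-1,2-dioxan-6-yl}methyl)mercury (both C3 epimers)
Conditions: Hg(OAc)2 (1.1 equiv), CH2Cl2, 0 °C → rt
Reagents that add atoms: mercury diacetate, CC(=O)O[Hg]OC(C)=O
Why: Cycloperoxymercuration: divalent mercury activates the 1,1-disubstituted C6 alkene, which reacts far faster than the E-1,2-disubstituted C11=C12 and C15=C16 bonds, and the terminal hydroperoxide oxygen attacks the more substituted carbon C6 in a 6-exo-trig closure that forms ring A. C6 is created here; in the chair-like transition state one C6 substituent must lie syn-axial to a C4 substituent whichever face reacts, so little intrinsic preference is expected, and the 6R epimer shown is separated from its C6 epimer by chromatography here or after step 15.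

Step 15
Reactants: 23 acetoxy({(4S,6R)-3-methoxy-4-methyl-6-[(2R,5E,9E)-2-methyl-10-phenyldeca-5,9-dien-1-yl]-4-[(triethylsilyl)oxy]-1,2-dioxan-6-yl}methyl)mercury (both C3 epimers)
Product: 24 triethyl({(4S,6R)-3-methoxy-4,6-dimethyl-6-[(2R,5E,9E)-2-methyl-10-phenyldeca-5,9-dien-1-yl]-1,2-dioxan-4-yl}oxy)silane (both C3 epimers)
Conditions: NaBH4, NaOH (2 M aq), THF, 0 °C
Reagents that add atoms: none
Why: Hydridodemercuration: the alkylmercury hydride formed with NaBH4 collapses by a radical chain to the C6 methyl group, and dialkyl peroxides and peroxy acetals survive cold alkaline borohydride. The β-peroxyalkyl radical can also close to an epoxide with O–O cleavage; a high hydride concentration at 0 °C holds this back.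

Step 16
Reactants: 24 triethyl({(4S,6R)-3-methoxy-4,6-dimethyl-6-[(2R,5E,9E)-2-methyl-10-phenyldeca-5,9-dien-1-yl]-1,2-dioxan-4-yl}oxy)silane (both C3 epimers); 25 tert-butyl[(1-methoxyethenyl)oxy]dimethylsilane
Product: 26 methyl 2-{(3S,4S,6R)-4,6-dimethyl-6-[(2R,5E,9E)-2-methyl-10-phenyldeca-5,9-dien-1-yl]-4-[(triethylsilyl)oxy]-1,2-dioxan-3-yl}acetate
Conditions: 25 (3 equiv), Me3SiOTf (1.1 equiv), CH2Cl2, −78 °C; NaHCO3 (aq)
Reagents that add atoms: none
Why: Mukaiyama-type addition to a peroxycarbenium ion: Me3SiOTf removes the C3 methoxy group from either C3 epimer and the silyl ketene acetal 25 adds to the cation, forming C2–C3. Attack is expected along the axial trajectory of the half-chair that keeps the electron-withdrawing C4–O bond pseudo-equatorial and the C4 methyl pseudo-axial, that is anti to this methyl group, which places the acetate arm cis to the C4 oxygen (3S). Selectivity is not expected to be complete, and the 3R epimer is removed after step 17.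

Step 17
Reactants: 26 methyl 2-{(3S,4S,6R)-4,6-dimethyl-6-[(2R,5E,9E)-2-methyl-10-phenyldeca-5,9-dien-1-yl]-4-[(triethylsilyl)oxy]-1,2-dioxan-3-yl}acetate
Product: 28 (3R,4aS,7aS)-3,4a-dimethyl-3-[(2R,5E,9E)-2-methyl-10-phenyldeca-5,9-dien-1-yl]-3,4,4a,7a-tetrahydrofuro[3,2-c][1,2]dioxin-6(7H)-one, via hydroxy ester 27 (not isolated)
Conditions: TsOH·H2O (0.5 equiv), CH2Cl2 with 2% MeOH, 0 °C → rt
Reagents that add atoms: none
Why: Acid cleavage of the tertiary triethylsilyl ether, then acid-catalysed lactonisation (5-exo-trig acyl substitution) of hydroxy ester 27, helped by the cis relation of hydroxyl and acetate arm and the fully substituted C4. C3, C4, C6 and C8 are not affected, and the peroxide tolerates catalytic sulfonic acid at room temperature.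

## Compound list

1 | 1-phenylprop-2-en-1-ol (racemic) | C=CC(O)c1ccccc1 | starting material
2 | triethyl orthoacetate (1,1,1-triethoxyethane) | CC(OCC)(OCC)OCC | starting material
3 | ethyl (4E)-5-phenylpent-4-enoate | CCOC(=O)CC/C=C/c1ccccc1 | intermediate
4 | (4E)-5-phenylpent-4-enal | O=CCC/C=C/c1ccccc1 | intermediate
5 | 5-bromopent-1-ene | C=CCCCBr | starting material
6 | 1-phenyl-1H-tetrazole-5-thiol | SC1=NN=NN1c1ccccc1 | starting material
7 | 5-(pent-4-en-1-ylsulfanyl)-1-phenyl-1H-tetrazole | C=CCCCSC1=NN=NN1c1ccccc1 | intermediate
8 | 5-(pent-4-ene-1-sulfonyl)-1-phenyl-1H-tetrazole | C=CCCCS(=O)(=O)C1=NN=NN1c1ccccc1 | intermediate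
9 | (5E,9E)-10-phenyldeca-1,5,9-triene | C=CCC/C=C/CC/C=C/c1ccccc1 | intermediate
10 | (R)-lactic acid, (2R)-2-hydroxypropanoic acid | C[C@@H](O)C(=O)O | starting material
11 | (2R,5R)-2-tert-butyl-5-methyl-1,3-dioxolan-4-one | C[C@H]1O[C@@H](C(C)(C)C)OC1=O | intermediate
12 | 2,3-dibromoprop-1-ene | C=C(Br)CBr | starting material
13 | (2R,5S)-5-(2-bromoprop-2-en-1-yl)-2-tert-butyl-5-methyl-1,3-dioxolan-4-one | C[C@@]1(CC(Br)=C)O[C@@H](C(C)(C)C)OC1=O | intermediate
14 | methyl (2S)-4-bromo-2-hydroxy-2-methylpent-4-enoate | C=C(Br)C[C@](C)(O)C(=O)OC | intermediate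
15 | methyl (2S)-4-bromo-2-methyl-2-[(triethylsilyl)oxy]pent-4-enoate | C=C(Br)C[C@](C)(O[Si](CC)(CC)CC)C(=O)OC | intermediate
16 | (2S)-4-bromo-2-methyl-2-[(triethylsilyl)oxy]pent-4-enal | C=C(Br)C[C@](C)(O[Si](CC)(CC)CC)C=O | intermediate
17 | {[(2S)-4-bromo-1,1-dimethoxy-2-methylpent-4-en-2-yl]oxy}triethylsilane | C=C(Br)C[C@](C)(O[Si](CC)(CC)CC)C(OC)OC | intermediate
18 | trimethylaluminium | C[Al](C)C | starting material
19 | dimethyl[(2R,5E,9E)-2-methyl-10-phenyldeca-5,9-dien-1-yl]alumane | C[C@H](CC/C=C/CC/C=C/c1ccccc1)C[Al](C)C | intermediate
20 | [(2R,5E,9E)-2-methyl-10-phenyldeca-5,9-dien-1-yl]zinc trifluoromethanesulfonate | C[C@H](CC/C=C/CC/C=C/c1ccccc1)C[Zn]OS(=O)(=O)C(F)(F)F | intermediate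
21 | triethyl{[(2S,6R,9E,13E)-1,1-dimethoxy-2,6-dimethyl-4-methylidene-14-phenyltetradeca-9,13-dien-2-yl]oxy}silane | C[C@H](CC/C=C/CC/C=C/c1ccccc1)CC(=C)C[C@](C)(O[Si](CC)(CC)CC)C(OC)OC | intermediate
22 | {[(2S,6R,9E,13E)-1-hydroperoxy-1-methoxy-2,6-dimethyl-4-methylidene-14-phenyltetradeca-9,13-dien-2-yl]oxy}triethylsilane (both C1 epimers) | C[C@H](CC/C=C/CC/C=C/c1ccccc1)CC(=C)C[C@](C)(O[Si](CC)(CC)CC)C(OC)OO | intermediate
23 | acetoxy({(4S,6R)-3-methoxy-4-methyl-6-[(2R,5E,9E)-2-methyl-10-phenyldeca-5,9-dien-1-yl]-4-[(triethylsilyl)oxy]-1,2-dioxan-6-yl}methyl)mercury (both C3 epimers) | C[C@H](CC/C=C/CC/C=C/c1ccccc1)C[C@]1(C[Hg]OC(C)=O)C[C@](C)(O[Si](CC)(CC)CC)C(OC)OO1 | intermediate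
24 | triethyl({(4S,6R)-3-methoxy-4,6-dimethyl-6-[(2R,5E,9E)-2-methyl-10-phenyldeca-5,9-dien-1-yl]-1,2-dioxan-4-yl}oxy)silane (both C3 epimers) | C[C@H](CC/C=C/CC/C=C/c1ccccc1)C[C@]1(C)C[C@](C)(O[Si](CC)(CC)CC)C(OC)OO1 | intermediate
25 | tert-butyl[(1-methoxyethenyl)oxy]dimethylsilane | C=C(OC)O[Si](C)(C)C(C)(C)C | starting material
26 | methyl 2-{(3S,4S,6R)-4,6-dimethyl-6-[(2R,5E,9E)-2-methyl-10-phenyldeca-5,9-dien-1-yl]-4-[(triethylsilyl)oxy]-1,2-dioxan-3-yl}acetate | C[C@H](CC/C=C/CC/C=C/c1ccccc1)C[C@]1(C)C[C@](C)(O[Si](CC)(CC)CC)[C@H](CC(=O)OC)OO1 | intermediate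
27 | methyl 2-{(3S,4S,6R)-4-hydroxy-4,6-dimethyl-6-[(2R,5E,9E)-2-methyl-10-phenyldeca-5,9-dien-1-yl]-1,2-dioxan-3-yl}acetate | C[C@H](CC/C=C/CC/C=C/c1ccccc1)C[C@]1(C)C[C@](C)(O)[C@H](CC(=O)OC)OO1 | intermediate
28 | (3R,4aS,7aS)-3,4a-dimethyl-3-[(2R,5E,9E)-2-methyl-10-phenyldeca-5,9-dien-1-yl]-3,4,4a,7a-tetrahydrofuro[3,2-c][1,2]dioxin-6(7H)-one | C[C@H](CC/C=C/CC/C=C/c1ccccc1)C[C@]1(C)C[C@]2(C)OC(=O)C[C@@H]2OO1 | target

## Step count and least certain steps

Total: 17 steps. Longest linear sequence: 12 steps (steps 6–17, from 10). The triene branch (steps 1–5) joins at step 12.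

**Step 12 (key step).** Three things may go wrong. Facial discrimination in the methylzirconation may be incomplete, leaving a C8 epimer that is hard to remove because C8 is remote from the other centres. Methyl may transfer to palladium in competition with the primary alkyl group, diverting 17 into its methyl-coupled analogue. Aluminium-to-zinc exchange may be sluggish. Fallback: set out from 9 and run the same carboalumination to alane 19, but oxidise it with O2 to (2R,5E,9E)-2-methyl-10-phenyldeca-5,9-dien-1-ol F1. Its enantiomeric purity is raised by lipase-catalysed acetylation (Burkholderia cepacia lipase, vinyl acetate), which is expected to remove the faster-reacting minor enantiomer as (2S,5E,9E)-2-methyl-10-phenyldeca-5,9-dien-1-yl acetate F2. F1 is converted with I2, PPh3 and imidazole into [(1E,5E,9R)-10-iodo-9-methyldeca-1,5-dien-1-yl]benzene F3, zinc is inserted (Zn, LiCl, THF) to give iodo[(2R,5E,9E)-2-methyl-10-phenyldeca-5,9-dien-1-yl]zinc F4, and F4 is coupled with 17 under PdCl2(dppf), which rejoins the route at 21. This separates the creation of C8 from the C–C coupling, lets C8 be upgraded before the fragments meet, and takes methyl ligands out of the coupling, at the cost of three more operations.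

**Step 13.** Ionisation of the C3 acetal may be slow, because its oxocarbenium ion is destabilised by the adjacent C4–O bond and shielded by the quaternary centre. Forcing conditions invite partial loss of the silyl ether and over-exchange to a geminal bis-hydroperoxide. Fallback: from 21 the C6–O bond is made first. Hydroperoxymercuration of the 1,1-disubstituted alkene with Hg(OAc)2 and H2O2 gives acetoxy{[(2S,6R,9E,13E)-4-hydroperoxy-1,1-dimethoxy-2,6-dimethyl-14-phenyl-2-[(triethylsilyl)oxy]tetradeca-9,13-dien-4-yl]methyl}mercury F5, which NaBH4 reduces to the tertiary hydroperoxide {[(2S,6R,9E,13E)-4-hydroperoxy-1,1-dimethoxy-2,4,6-trimethyl-14-phenyltetradeca-9,13-dien-2-yl]oxy}triethylsilane F6. Me3SiOTf in CH2Cl2 at low temperature then ionises the acetal and the tethered hydroperoxide closes ring A by intramolecular acetal exchange, returning to 24. The peroxide oxygen is delivered intramolecularly, so neither excess H2O2 nor a protic solvent is present at the ionisation stage.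

**Step 14.** Facial selectivity at C6 is likely to be poor, because neither chair-like transition state avoids a syn-axial contact with a C4 substituent, and the C6 epimers may be hard to separate while C3 is also a mixture. Fallback: from 23, anion exchange with KBr gives bromo({(4S,6R)-3-methoxy-4-methyl-6-[(2R,5E,9E)-2-methyl-10-phenyldeca-5,9-dien-1-yl]-4-[(triethylsilyl)oxy]-1,2-dioxan-6-yl}methyl)mercury F7 and its C6 epimer, which are separated at this stage. Peroxymercuration is reversible in the presence of strong acid, so the unwanted C6 epimer is returned to the equilibrium mixture with catalytic HClO4 and Hg(OAc)2 and separated again. The 6R bromide F7 is reduced with NaBH4 and rejoins the route at 24. The step thus becomes a separation-and-recycle loop under reversible conditions.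

**Step 16.** The nucleophile may attack the wrong face of the peroxycarbenium ion: the competing half-chair with the silyloxy group pseudo-axial avoids the syn-axial methyl pair and leads to the 3R epimer, which cannot give the cis-fused lactone. Lewis acid-induced O–O cleavage is a second loss channel. Fallback: from 21, aqueous HCl in THF removes acetal and silyl ether to give (2S,6R,9E,13E)-2-hydroxy-2,6-dimethyl-4-methylidene-14-phenyltetradeca-9,13-dienal F8. The ylide Ph3P=C=C=O acylates the hydroxyl and closes by intramolecular Wittig reaction to the butenolide (5S)-5-methyl-5-[(4R,7E,11E)-4-methyl-2-methylidene-12-phenyldodeca-7,11-dien-1-yl]furan-2(5H)-one F9. Hydroperoxymercuration of its 1,1-disubstituted alkene (Hg(OAc)2, H2O2) gives acetoxy{[(4R,7E,11E)-2-hydroperoxy-4-methyl-1-[(2S)-2-methyl-5-oxo-2,5-dihydrofuran-2-yl]-12-phenyldodeca-7,11-dien-2-yl]methyl}mercury F10, and NaBH4 gives the hydroperoxide (5S)-5-[(4R,7E,11E)-2-hydroperoxy-2,4-dimethyl-12-phenyldodeca-7,11-dien-1-yl]-5-methylfuran-2(5H)-one F11. Et2NH in CF3CH2OH then induces 6-exo oxa-Michael addition of the hydroperoxide to C3 of the butenolide, which can only give the cis ring fusion, and the route is rejoined at 28 after separation from its C6 epimer. The C3/C4 relationship is then fixed by ring geometry and no longer depends on facial selectivity.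

## Further compounds

F1 | step 12 | (2R,5E,9E)-2-methyl-10-phenyldeca-5,9-dien-1-ol | C[C@H](CC/C=C/CC/C=C/c1ccccc1)CO
F2 | step 12 | (2S,5E,9E)-2-methyl-10-phenyldeca-5,9-dien-1-yl acetate | C[C@@H](CC/C=C/CC/C=C/c1ccccc1)COC(C)=O
F3 | step 12 | [(1E,5E,9R)-10-iodo-9-methyldeca-1,5-dien-1-yl]benzene | C[C@H](CC/C=C/CC/C=C/c1ccccc1)CI
F4 | step 12 | iodo[(2R,5E,9E)-2-methyl-10-phenyldeca-5,9-dien-1-yl]zinc | C[C@H](CC/C=C/CC/C=C/c1ccccc1)C[Zn]I
F5 | step 13 | acetoxy{[(2S,6R,9E,13E)-4-hydroperoxy-1,1-dimethoxy-2,6-dimethyl-14-phenyl-2-[(triethylsilyl)oxy]tetradeca-9,13-dien-4-yl]methyl}mercury (both C4 epimers) | C[C@H](CC/C=C/CC/C=C/c1ccccc1)CC(C[Hg]OC(C)=O)(OO)C[C@](C)(O[Si](CC)(CC)CC)C(OC)OC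
F6 | step 13 | {[(2S,6R,9E,13E)-4-hydroperoxy-1,1-dimethoxy-2,4,6-trimethyl-14-phenyltetradeca-9,13-dien-2-yl]oxy}triethylsilane (both C4 epimers) | C[C@H](CC/C=C/CC/C=C/c1ccccc1)CC(C)(OO)C[C@](C)(O[Si](CC)(CC)CC)C(OC)OC
F7 | step 14 | bromo({(4S,6R)-3-methoxy-4-methyl-6-[(2R,5E,9E)-2-methyl-10-phenyldeca-5,9-dien-1-yl]-4-[(triethylsilyl)oxy]-1,2-dioxan-6-yl}methyl)mercury (both C3 epimers) | C[C@H](CC/C=C/CC/C=C/c1ccccc1)C[C@]1(C[Hg]Br)C[C@](C)(O[Si](CC)(CC)CC)C(OC)OO1
F8 | step 16 | (2S,6R,9E,13E)-2-hydroxy-2,6-dimethyl-4-methylidene-14-phenyltetradeca-9,13-dienal | C[C@H](CC/C=C/CC/C=C/c1ccccc1)CC(=C)C[C@](C)(O)C=O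
F9 | step 16 | (5S)-5-methyl-5-[(4R,7E,11E)-4-methyl-2-methylidene-12-phenyldodeca-7,11-dien-1-yl]furan-2(5H)-one | C[C@H](CC/C=C/CC/C=C/c1ccccc1)CC(=C)C[C@]1(C)OC(=O)C=C1
F10 | step 16 | acetoxy{[(4R,7E,11E)-2-hydroperoxy-4-methyl-1-[(2S)-2-methyl-5-oxo-2,5-dihydrofuran-2-yl]-12-phenyldodeca-7,11-dien-2-yl]methyl}mercury (both C2 epimers) | C[C@H](CC/C=C/CC/C=C/c1ccccc1)CC(C[Hg]OC(C)=O)(OO)C[C@]1(C)OC(=O)C=C1
F11 | step 16 | (5S)-5-[(4R,7E,11E)-2-hydroperoxy-2,4-dimethyl-12-phenyldodeca-7,11-dien-1-yl]-5-methylfuran-2(5H)-one (both C2 epimers) | C[C@H](CC/C=C/CC/C=C/c1ccccc1)CC(C)(OO)C[C@]1(C)OC(=O)C=C1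
A1 | alternative 1 | 2-{(3S,4R,6R)-6-[(2R)-5-(acetyloxy)-2-methylpentyl]-4,6-dimethyl-1,2-dioxan-3-yl}acetic acid | C[C@H](CCCOC(C)=O)C[C@]1(C)C[C@@H](C)[C@H](CC(=O)O)OO1
A2 | alternative 1 | (4R)-5-[(3R,4aS,7aS)-3,4a-dimethyl-6-oxohexahydro-3H-furo[3,2-c][1,2]dioxin-3-yl]-4-methylpentyl acetate | C[C@H](CCCOC(C)=O)C[C@]1(C)C[C@]2(C)OC(=O)C[C@@H]2OO1
A3 | alternative 2 | tert-butyl (3S)-3-{[(3R,5R)-8-{[tert-butyl(dimethyl)silyl]oxy}-3,5-dimethyloct-1-en-3-yl]peroxy}-4-methylpent-4-enoate | C[C@H](CCCO[Si](C)(C)C(C)(C)C)C[C@](C)(C=C)OO[C@@H](CC(=O)OC(C)(C)C)C(C)=C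
A4 | alternative 2 | tert-butyl 2-{(3S,6R)-6-[(2R)-5-{[tert-butyl(dimethyl)silyl]oxy}-2-methylpentyl]-4,6-dimethyl-3,6-dihydro-1,2-dioxin-3-yl}acetate | C[C@H](CCCO[Si](C)(C)C(C)(C)C)C[C@]1(C)C=C(C)[C@H](CC(=O)OC(C)(C)C)OO1
A5 | alternative 3 | acetoxy({(3S,4S,6R)-3-methoxy-4-methyl-6-[(2R,5E,9E)-2-methyl-10-phenyldeca-5,9-dien-1-yl]-4-[(triethylsilyl)oxy]-1,2-dioxan-6-yl}methyl)mercury | C[C@H](CC/C=C/CC/C=C/c1ccccc1)C[C@]1(C[Hg]OC(C)=O)C[C@](C)(O[Si](CC)(CC)CC)[C@@H](OC)OO1
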